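The earlier runs and the new flask were generated by integration on assumed constants.

Winter and dusk are one recipe stopped at two times, 2.5 d and 4.0 d, and we want the length of their chains at the stop.

| flask | free monomer | transfer agent | initiator | remark | time |
|---|---|---|---|---|---|
| cedar | 1.9 M | 0.057 M | 27 mM | run made earlier |  |
| elm | 1.9 M | 0.057 M | 42 mM | run made earlier |  |
| birch | 1.9 M | 0.029 M | 19 mM | run made earlier |  |
| winter | 1.9 M | 0.0570 M | 19 mM |  | 2.5 d |
| dusk | 1.9 M | 0.0570 M | 19 mM |  | 4.0 d |

| run | time / d | monomer in chains / % | free monomer / % |
|---|---|---|---|
| cedar | 0.167 | 79.7 | 20.7 |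
| cedar | 0.500 | 91.3 | 9.3 |
| cedar | 0.833 | 92.3 | 7.2 |
| cedar | 1.25 | 92.3 | 7.1 |
| cedar | 2.08 | 92.1 | 7.7 |
| cedar | 2.50 | 91.3 | 6.2 |
| elm | 0.167 | 92.3 | 7.9 |
| elm | 0.500 | 98.2 | 1.5 |
| elm | 0.833 | 99.1 | 0.2 |
| elm | 1.25 | 98.9 | 0.5 |
| elm | 2.08 | 98.2 | 0 |
| elm | 2.50 | 98.2 | 1.1 |
| birch | 0.208 | 81.1 | 18.3 |
| birch | 0.625 | 95.7 | 3.7 |
| birch | 1.25 | 97.0 | 1.9 |
| birch | 1.67 | 97.1 | 1.5 |
| birch | 2.50 | 98.2 | 1.5 |

(each reading ± 0.5 percentage points)

- the average divides the monomer in chains by the number of chains begun, living and dead together
- the earlier runs do not show the number of chains; that part of a forecast is a guess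

* which of the two ends with the longer chains by the average number of monomer units in a chain (chains begun, living or dead) ("neither" if they lie within 10 %) (winter / dusk / neither)
* average number of monomer units in a chain (chains begun, living or dead) at the end, winter
* average number of monomer units in a chain (chains begun, living or dead) at the end, dusk

Let us run cedar in slow motion. In the first instants the reaction is quick: by 0.167 d free monomer is down to 20.7 %. In the middle it slows, with 9.3 % at 0.500 d. Then the readings stay near 7.1 %, though free monomer remains, so we take it that whatever carries the reaction dies first. Elm, with more initiator, stops lower. Birch, with less transfer agent and less initiator, stops lower too.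

So we suppose that initiator begins living ends, that each takes up free monomer at a rate proportional to free monomer, and that each dies by a pseudo-first-order loss proportional to transfer agent. The logarithmic rate of free monomer then follows the living ends present, and their time integral is the number begun divided by that loss rate. Integrated, the reach, the natural logarithm of free monomer charged over free monomer at the stop, is a constant times initiator charged over transfer agent charged, and the monomer charge cancels. Cedar's plateau reading gives 5.58 for this constant, the reach per unit of that ratio. Birch reads 6.41, but its 1.5 % lies nearer the scatter of 0.5 percentage points, so we keep cedar's.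

For winter and dusk this leaves 15.5 % of the free monomer. Birch, with the same initiator and half the transfer agent of winter, read flat within scatter from 1.25 d on, earlier than either stop, so we expect one plateau. Our guess of one chain per initiator charged gives 84.5 for both.

The forecast also says neither, but with 50 for winter and 50 for dusk: “I take about 33 mM”. Its length is shorter than ours, and the count of chains is the part we both guess.

The flask gives neither, with 82.7 for winter and 81.9 for dusk.

    free monomer + initiator → living end + monomer in chains (k = 3.60 L mol⁻¹ h⁻¹)
    free monomer + living end → monomer in chains + living end, rate k2*[living end]*[free monomer] (k = 26.8 L mol⁻¹ h⁻¹)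
    living end + transfer agent → dead chain (kL = 6.24 L mol⁻¹ h⁻¹)
    initiator → spent initiator (k = 0.198 h⁻¹)
    monomer in chains → over-reaction product (k = 2.64 × 10⁻⁴ h⁻¹)

Winter ends with 18.5 % of its free monomer and 0.0184 M of dead chain, against our 15.5 % and the forecast's 33 mM of chains. In dusk the living end has a half-life of 0.092 d at 0.0609 d, far shorter than the 110 d half-life of monomer in chains. At 4.0 d dusk holds 79.5 % in chains and 1.99 % as over-reaction product. A neighbour of dusk charged with 1.1 M of free monomer keeps the same ratio of initiator to transfer agent, so our reckoning gives the same 15.5 % and a length of 48.9; that neighbour keeps 19 % of its free monomer and gives 48.1.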